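**Strategy.** The synthesis rests on cutting N1–C7a and C7–Br at once. On the benzo ring of the indole, the ring-fusion carbon C7a is bonded to N1 and the adjacent C7 holds a bromine. This is the pattern an aryne spanning C7–C7a leaves when a tethered nitrogen adds to one end and the carbanion at the other end is brominated. One operation should thus close the five-membered ring and place the C7 bromine. The precursor is a Boc-protected 2-arylethylamine whose arene bears triflate (future C7a), trimethylsilyl (future C7) and the C5 bromine, made from 2-(2-aminoethyl)phenol by dibromination and a retro-Brook silyl shift. Boc removal, dehydrogenation and C3 bromination complete the route.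

Key step: step 5

Assumption: the counter-ion of the anionic intermediates 14 to 16 is written as sodium, although caesium may take its place once CsF is added; the bonds formed are the same.

**Step 1**
Reactants: 1 2-(2-aminoethyl)phenol; 2 di-tert-butyl dicarbonate
Product: 3 tert-butyl N-[2-(2-hydroxyphenyl)ethyl]carbamate
Conditions: Boc2O (1.05 equiv), THF, 0 °C to rt
Reagents that add atoms: di-tert-butyl dicarbonate, CC(C)(C)OC(=O)OC(=O)OC(C)(C)C
Why: The aliphatic amine is far more nucleophilic than the phenol and should be acylated selectively in the absence of an acyl-transfer catalyst (chemoselective N-tert-butoxycarbonylation).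

**Step 2**
Reactants: 3 tert-butyl N-[2-(2-hydroxyphenyl)ethyl]carbamate; 4 N-bromosuccinimide
Product: 6 tert-butyl N-[2-(3,5-dibromo-2-hydroxyphenyl)ethyl]carbamate, via para-monobromide 5 (not isolated)
Conditions: NBS (2.05 equiv), MeCN, 0 °C to rt
Reagents that add atoms: N-bromosuccinimide, O=C1CCC(=O)N1Br
Why: The free hydroxyl group directs electrophilic aromatic bromination to its para position and to its one open ortho position, while the carbamate and the positions meta to oxygen should stay untouched.

**Step 3**
Reactants: 6 tert-butyl N-[2-(3,5-dibromo-2-hydroxyphenyl)ethyl]carbamate; 7 hexamethyldisilazane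
Product: 10 tert-butyl N-[2-(5-bromo-2-hydroxy-3-(trimethylsilyl)phenyl)ethyl]carbamate, via silyl ether 8 (not isolated), via aryllithium 9 (not isolated)
Conditions: HMDS, THF, 65 °C, then evaporation; n-BuLi (2.1 equiv), THF, −78 °C; aq. NH4Cl
Reagents that add atoms: hexamethyldisilazane, C[Si](C)(C)N[Si](C)(C)C
Why: HMDS silylates the phenol, the first equivalent of n-BuLi removes the carbamate N–H, and the second should undergo bromine–lithium exchange preferentially at the bromine ortho to oxygen (as with 2,4-dibromoanisole), after which aryllithium 9 takes the silyl group from oxygen in an anionic 1,3-shift from oxygen to carbon (retro-Brook rearrangement) to give the phenoxide that is protonated on work-up.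

**Step 4**
Reactants: 10 tert-butyl N-[2-(5-bromo-2-hydroxy-3-(trimethylsilyl)phenyl)ethyl]carbamate; 11 N-phenylbis(trifluoromethanesulfonimide)
Product: 12 tert-butyl N-[2-(5-bromo-2-(trifluoromethylsulfonyloxy)-3-(trimethylsilyl)phenyl)ethyl]carbamate
Conditions: PhNTf2, DBU, MeCN, rt to 40 °C
Reagents that add atoms: N-phenylbis(trifluoromethanesulfonimide), O=S(=O)(N(c1ccccc1)S(=O)(=O)C(F)(F)F)C(F)(F)F
Why: The phenoxide formed with DBU should be O-sulfonylated by the mild triflyl donor PhNTf2, which leaves the carbamate N–H and the aryl–silicon bond alone (phenol triflation).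

**Step 5**
Reactants: 12 tert-butyl N-[2-(5-bromo-2-(trifluoromethylsulfonyloxy)-3-(trimethylsilyl)phenyl)ethyl]carbamate; 13 carbon tetrabromide
Product: 17 tert-butyl 5,7-dibromoindoline-1-carboxylate, via sodium carbamate 14 (not isolated), via aryne 15 (not isolated), via aryl anion 16 (not isolated)
Conditions: NaH (1.0 equiv), THF, 0 °C; then CBr4 (3 equiv), CsF (3 equiv), 18-crown-6, THF, 0 °C to rt; H2O
Reagents that add atoms: carbon tetrabromide, BrC(Br)(Br)Br
Why: Proposed new method: NaH converts the carbamate into its sodium salt 14 with loss of H2 so that no acidic N–H remains, fluoride then attacks silicon and triflate departs to give aryne 15 across the carbons that become C7 and C7a, the nitrogen adds to the nearer aryne carbon to form N1–C7a, and the resulting aryl anion 16, held by chelation of its counter-ion to the Boc carbonyl, attacks a bromine of CBr4 to form C7–Br and tribromomethanide. The closest known reaction types are the fluoride-triggered intramolecular amination of ortho-silylaryl triflates that gives indolines after protonation, the three-component aminohalogenation of arynes with amines and tetrahalomethanes, and the halogenation of C7-lithiated N-Boc-indoline. The pyrrolidine ring closes in a 5-exo-dig mode, since the attacked aryne carbon lies in the new ring and its partner outside it. No stereocenter is formed. Regioselectivity is required and is secured by the two-carbon tether, which lets nitrogen reach only C7a, and is reinforced by the C5 bromine, whose inductive effect favours negative charge at C7. Bromination must outrun protonation, which the absence of N–H, the use of THF in place of the C–H acidic acetonitrile, a dry fluoride source and an excess of CBr4 should ensure.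

**Step 6**
Reactants: 17 tert-butyl 5,7-dibromoindoline-1-carboxylate
Product: 18 5,7-dibromoindoline
Conditions: TFA, CH2Cl2, 0 °C to rt; aq. NaHCO3
Reagents that add atoms: none
Why: Acidolysis of the tert-butyl carbamate (loss of isobutene, then decarboxylation) should free the indoline nitrogen, and the aryl bromides are inert to TFA.

**Step 7**
Reactants: 18 5,7-dibromoindoline
Product: 19 5,7-dibromoindole
Conditions: DDQ (1.1 equiv), toluene, rt
Reagents that add atoms: none
Why: DDQ abstracts hydride from C2 of the N-unsubstituted indoline and loss of a proton from C3 aromatises the five-membered ring (quinone dehydrogenation of an indoline to an indole), with the gain in aromaticity as driving force.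

**Step 8**
Reactants: 19 5,7-dibromoindole; 4 N-bromosuccinimide
Product: 20 3,5,7-tribromoindole
Conditions: NBS (1.0 equiv), DMF, 0 °C, dark
Reagents that add atoms: N-bromosuccinimide, O=C1CCC(=O)N1Br
Why: C3 is the most nucleophilic position of the indole, so one equivalent of NBS should brominate it selectively (electrophilic aromatic substitution), and the two benzo-ring bromines temper the ring against over-bromination.

**Compound list**
1 | 2-(2-aminoethyl)phenol | NCCc1ccccc1O | starting material
2 | di-tert-butyl dicarbonate | CC(C)(C)OC(=O)OC(=O)OC(C)(C)C | starting material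
3 | tert-butyl N-[2-(2-hydroxyphenyl)ethyl]carbamate | CC(C)(C)OC(=O)NCCc1ccccc1O | intermediate
4 | N-bromosuccinimide | O=C1CCC(=O)N1Br | starting material
5 | tert-butyl N-[2-(5-bromo-2-hydroxyphenyl)ethyl]carbamate (para-monobromide) | CC(C)(C)OC(=O)NCCc1cc(Br)ccc1O | intermediate
6 | tert-butyl N-[2-(3,5-dibromo-2-hydroxyphenyl)ethyl]carbamate | CC(C)(C)OC(=O)NCCc1cc(Br)cc(Br)c1O | intermediate
7 | hexamethyldisilazane | C[Si](C)(C)N[Si](C)(C)C | starting material
8 | tert-butyl N-[2-(3,5-dibromo-2-(trimethylsilyloxy)phenyl)ethyl]carbamate (silyl ether) | CC(C)(C)OC(=O)NCCc1cc(Br)cc(Br)c1O[Si](C)(C)C | intermediate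
9 | tert-butyl N-lithio-N-[2-(5-bromo-3-lithio-2-(trimethylsilyloxy)phenyl)ethyl]carbamate (aryllithium) | [Li]N(CCc1cc(Br)cc([Li])c1O[Si](C)(C)C)C(=O)OC(C)(C)C | intermediate
10 | tert-butyl N-[2-(5-bromo-2-hydroxy-3-(trimethylsilyl)phenyl)ethyl]carbamate | CC(C)(C)OC(=O)NCCc1cc(Br)cc([Si](C)(C)C)c1O | intermediate
11 | N-phenylbis(trifluoromethanesulfonimide) | O=S(=O)(N(c1ccccc1)S(=O)(=O)C(F)(F)F)C(F)(F)F | starting material
12 | tert-butyl N-[2-(5-bromo-2-(trifluoromethylsulfonyloxy)-3-(trimethylsilyl)phenyl)ethyl]carbamate | CC(C)(C)OC(=O)NCCc1cc(Br)cc([Si](C)(C)C)c1OS(=O)(=O)C(F)(F)F | intermediate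
13 | carbon tetrabromide | BrC(Br)(Br)Br | starting material
14 | sodium salt of 12 at the carbamate nitrogen (sodium carbamate) | CC(C)(C)OC(=O)[N-]CCc1cc(Br)cc([Si](C)(C)C)c1OS(=O)(=O)C(F)(F)F.[Na+] | intermediate
15 | sodium salt of tert-butyl N-[2-(5-bromo-2,3-didehydrophenyl)ethyl]carbamate (aryne) | CC(C)(C)OC(=O)[N-]CCC1=CC(Br)=CC#C1.[Na+] | intermediate
16 | sodium 5-bromo-1-(tert-butoxycarbonyl)indolin-7-ide (aryl anion) | CC(C)(C)OC(=O)N1CCc2cc(Br)c[c-]c21.[Na+] | intermediate
17 | tert-butyl 5,7-dibromoindoline-1-carboxylate | CC(C)(C)OC(=O)N1CCc2cc(Br)cc(Br)c21 | intermediate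
18 | 5,7-dibromoindoline | Brc1cc(Br)c2NCCc2c1 | intermediate
19 | 5,7-dibromoindole | Brc1cc(Br)c2[nH]ccc2c1 | intermediate
20 | 3,5,7-tribromoindole | Brc1cc(Br)c2[nH]cc(Br)c2c1 | target

Total step count: 8. Longest linear sequence: 8 steps (from 1 to 20).

**Steps most likely to fail**

Step 5 (the proposed new method). The C7 anion may pick up a proton before it meets CBr4. The sodium carbamate may also be N-brominated, or may attack a triflyl sulfur, before the aryne is released. The fallback uses known chemistry and sets out from 12. CsF in acetonitrile at room temperature without a bromine donor should effect the established fluoride-triggered aryne amination with proton transfer. It passes through tert-butyl N-[2-(5-bromo-2,3-didehydrophenyl)ethyl]carbamate F1, which is not isolated, to tert-butyl 5-bromoindoline-1-carboxylate F2. TFA in CH2Cl2 then gives 5-bromoindoline F3. NBS (1.0 equiv) in acetonitrile at 0 °C should brominate C7, the only open position activated by the free amine, since the para position C5 is occupied. This returns the route at 18.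

Step 3. Exchange may take place at the para bromine, or the aryllithium may be protonated by carbamate N–H that has not yet been removed, so that the wrong halogen is lost or the ring is simply debrominated. The irreversible silyl shift should help, since only the ortho-lithiated species can undergo it. The fallback sets out from 3. NBS (1.0 equiv) in acetonitrile at −20 °C should stop at the para-monobromide 5, which is isolated this time. N-Iodosuccinimide with catalytic TsOH iodinates the remaining ortho position to give tert-butyl N-[2-(5-bromo-2-hydroxy-3-iodophenyl)ethyl]carbamate F4. HMDS converts it into tert-butyl N-[2-(5-bromo-3-iodo-2-(trimethylsilyloxy)phenyl)ethyl]carbamate F5. n-BuLi (2.1 equiv) at −100 °C then exchanges iodine far faster than bromine, so the route is rejoined at aryllithium 9 and, after the silyl shift and work-up, at 10.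

Step 7. Hydride abstraction may stall on the electron-poor ring, or the quinone may add to the product indole. The fallback sets out from 18 and replaces the quinone by a halogenation–elimination sequence. N-Chlorination with trichloroisocyanuric acid (0.35 equiv) in CH2Cl2 at 0 °C gives 5,7-dibromo-1-chloroindoline F6. DBU then removes HCl across N1–C2 to give 5,7-dibromo-3H-indole F7, which tautomerises to 19.

**Further compounds**
F1 | step 5 | tert-butyl N-[2-(5-bromo-2,3-didehydrophenyl)ethyl]carbamate | CC(C)(C)OC(=O)NCCC1=CC(Br)=CC#C1
F2 | step 5 | tert-butyl 5-bromoindoline-1-carboxylate | CC(C)(C)OC(=O)N1CCc2cc(Br)ccc21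
F3 | step 5 | 5-bromoindoline | Brc1ccc2NCCc2c1
F4 | step 3 | tert-butyl N-[2-(5-bromo-2-hydroxy-3-iodophenyl)ethyl]carbamate | CC(C)(C)OC(=O)NCCc1cc(Br)cc(I)c1O
F5 | step 3 | tert-butyl N-[2-(5-bromo-3-iodo-2-(trimethylsilyloxy)phenyl)ethyl]carbamate | CC(C)(C)OC(=O)NCCc1cc(Br)cc(I)c1O[Si](C)(C)C
F6 | step 7 | 5,7-dibromo-1-chloroindoline | ClN1CCc2cc(Br)cc(Br)c21
F7 | step 7 | 5,7-dibromo-3H-indole | Brc1cc(Br)c2N=CCc2c1
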